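**Plan**

1. Locants: upper chromanone unprimed (ring A = benzo ring, ring C = pyranone), lower flavanone double-primed. The retrosynthesis cuts the seven O–benzyl bonds, then the lower ring C at O1''–C8a'' (aryl fluoride displacement) and C4''–C4a'' (aryllithium acylation), then the upper ring C at C8a–O1 and C4a–C4, then C2–C3 (aldol).
2. Enabling feature: upper ring A is a phloroglucinol nucleus joined to ring C only through the adjacent carbons C8a (bonded to O1) and C4a (bonded to the C4 carbonyl). This ortho O/acyl pattern is what an aryne leaves when an alkoxide adds and the resulting aryl anion is acylated.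
3. Forward: fluororesorcinol-derived arylacetic acid → (R)-oxazolidinone imide → syn aldol (C2–C3) → Weinreb amide silyl ether. The aryne annulation then closes the upper ring C onto ring A, and C4 is reduced and silylated at once.
4. The fluoroarene (future lower ring A) is lithiated next to fluorine, acylated with an (S)-β-silyloxy Weinreb amide and closed to the lower ring C by fluoride-triggered SNAr. Desilylation, oxidation and hydrogenolysis finish the route.
5. Stereochemistry: C2 and C3 (R,R; 2,3-cis) come from the auxiliary-controlled syn aldol and are carried with retention. C2'' (S) comes from a catalyst-controlled transfer hydrogenation and is retained in the SNAr. The C4 carbinol centre is temporary.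

Key step: step 12

Remarks on the chemistry: Bn = benzyl. The C4 carbinol centre of 26, 27 and 32–36 is drawn as the all-cis epimer expected from step 13; it is removed in step 21, so the other epimer would serve equally. Compound 4 is racemic and the C4 centre of 24 is undefined; both are transient.

**Route**

Step 1
Reactants: 1 5-fluororesorcinol
Product: 2 1,3-bis(benzyloxy)-5-fluorobenzene
Conditions: BnBr, K2CO3, DMF, 60 °C
Reagents that add atoms: benzyl bromide, BrCc1ccccc1
Why: Williamson ether synthesis on both phenols installs the benzyl groups that are removed at the very end by neutral hydrogenolysis.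

Step 2
Reactants: 2 1,3-bis(benzyloxy)-5-fluorobenzene
Product: 3 2,4-bis(benzyloxy)-6-fluorobenzaldehyde
Conditions: POCl3, DMF, 0 → 60 °C; then H2O
Reagents that add atoms: N,N-dimethylformamide, CN(C)C=O; water, O
Why: Vilsmeier–Haack formylation of the electron-rich arene should go para to one benzyloxy group and ortho to fluorine, the site between the two benzyloxy groups being the more hindered one.

Step 3
Reactants: 3 2,4-bis(benzyloxy)-6-fluorobenzaldehyde
Product: 5 2-[2,4-bis(benzyloxy)-6-fluorophenyl]acetonitrile, via 4-tosyl-2-oxazoline 4 (not isolated)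
Conditions: TosMIC, t-BuOK, DME, −40 °C; then MeOH, reflux
Reagents that add atoms: p-toluenesulfonylmethyl isocyanide (TosMIC), Cc1ccc(cc1)S(=O)(=O)C[N+]#[C-]
Why: Van Leusen reductive cyanation: the TosMIC anion adds to the aldehyde to form oxazoline 4, which ring-opens and on methanolysis loses methyl formate and sulfinate to give the one-carbon-homologated nitrile.

Step 4
Reactants: 5 2-[2,4-bis(benzyloxy)-6-fluorophenyl]acetonitrile
Product: 6 2-[2,4-bis(benzyloxy)-6-fluorophenyl]acetic acid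
Conditions: KOH, EtOH/H2O, reflux; then aq HCl
Reagents that add atoms: water, O
Why: Alkaline nitrile hydrolysis to the arylacetic acid; benzyl ethers and the unactivated aryl fluoride tolerate hydroxide.

Step 5
Reactants: 6 2-[2,4-bis(benzyloxy)-6-fluorophenyl]acetic acid; 7 (R)-4-benzyloxazolidin-2-one
Product: 9 (R)-4-benzyl-3-{2-[2,4-bis(benzyloxy)-6-fluorophenyl]acetyl}oxazolidin-2-one, via mixed pivalic anhydride 8 (not isolated)
Conditions: t-BuCOCl, Et3N, THF, −20 °C; then LiCl, 7, rt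
Reagents that add atoms: none
Why: N-Acylation of the oxazolidinone through the mixed pivalic anhydride 8, promoted by LiCl, is the standard route to Evans imides.

Step 6
Reactants: 9 (R)-4-benzyl-3-{2-[2,4-bis(benzyloxy)-6-fluorophenyl]acetyl}oxazolidin-2-one; 10 3,4-bis(benzyloxy)benzaldehyde
Product: 12 (R)-4-benzyl-3-{(2R,3R)-3-[3,4-bis(benzyloxy)phenyl]-2-[2,4-bis(benzyloxy)-6-fluorophenyl]-3-hydroxypropanoyl}oxazolidin-2-one (syn aldol), via boron enolate 11 (not isolated)
Conditions: n-Bu2BOTf, i-Pr2NEt, CH2Cl2, −78 → 0 °C; 10, −78 → 0 °C; pH 7 buffer, MeOH, H2O2, 0 °C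
Reagents that add atoms: none
Why: Evans syn aldol: soft enolisation gives the Z(O) boron enolate 11, which reacts through a closed chair (Zimmerman–Traxler) transition state on the face opposite the auxiliary benzyl group, so the (R)-auxiliary sets both new centres as (2R,3R) with the α-aryl and hydroxyl groups syn.

Step 7
Reactants: 12 syn aldol imide
Product: 13 (2R,3R)-3-[3,4-bis(benzyloxy)phenyl]-2-[2,4-bis(benzyloxy)-6-fluorophenyl]-3-hydroxy-N-methoxy-N-methylpropanamide
Conditions: AlMe3, MeONHMe·HCl, CH2Cl2, 0 °C; then 12, −10 → 0 °C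
Reagents that add atoms: N,O-dimethylhydroxylamine hydrochloride, CNOC.Cl
Why: Weinreb transamination of the aldol imide by the aluminium amide, assisted by the free β-hydroxyl, is non-basic, so the acidic α-aryl centre is not epimerised and the auxiliary is recovered.

Step 8
Reactants: 13 β-hydroxy Weinreb amide
Product: 14 (2R,3R)-3-[3,4-bis(benzyloxy)phenyl]-2-[2,4-bis(benzyloxy)-6-fluorophenyl]-N-methoxy-N-methyl-3-(trimethylsilyloxy)propanamide
Conditions: Me3SiCl, imidazole, CH2Cl2, 0 °C; used after filtration through Et3N-deactivated silica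
Reagents that add atoms: chlorotrimethylsilane, C[Si](C)(C)Cl
Why: O-Silylation of the secondary alcohol gives a latent alkoxide that fluoride will unmask in step 12 without any O–H proton being present.

Step 9
Reactants: 15 3,5-bis(benzyloxy)phenol
Product: 16 3,5-bis(benzyloxy)phenyl N-isopropylcarbamate
Conditions: i-PrNCO, Et3N (cat.), CH2Cl2, rt
Reagents that add atoms: isopropyl isocyanate, CC(C)N=C=O
Why: Carbamoylation of the phenol with an isocyanate installs the directing group for ortho-metalation.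

Step 10
Reactants: 16 3,5-bis(benzyloxy)phenyl N-isopropylcarbamate
Product: 19 3,5-bis(benzyloxy)-2-(trimethylsilyl)phenyl N-isopropylcarbamate, via N-silyl carbamate 17 (not isolated), via ortho-lithio carbamate 18 (not isolated)
Conditions: t-BuMe2SiOTf, TMEDA, Et2O, 0 °C → rt; n-BuLi, TMEDA, −78 °C; Me3SiCl, −78 °C → rt; aqueous acidic work-up
Reagents that add atoms: chlorotrimethylsilane, C[Si](C)(C)Cl
Why: Directed ortho-metalation: after in situ N-silylation (17) the carbamate directs lithiation to the two equivalent ortho positions (18), each also flanked by a benzyloxy group, Me3SiCl quenches the anion and aqueous acid removes the N-silyl group.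

Step 11
Reactants: 19 3,5-bis(benzyloxy)-2-(trimethylsilyl)phenyl N-isopropylcarbamate
Product: 21 3,5-bis(benzyloxy)-2-(trimethylsilyl)phenyl trifluoromethanesulfonate, via silyl phenol 20 (not isolated)
Conditions: Et2NH, DBU, MeCN, 40 °C; then PhNTf2, rt
Reagents that add atoms: N-phenylbis(trifluoromethanesulfonimide), O=S(=O)(N(c1ccccc1)S(=O)(=O)C(F)(F)F)C(F)(F)F
Why: Amine-mediated carbamate cleavage (the isocyanate is trapped as a urea) frees phenol 20, which is triflated in the same flask to the ortho-silylaryl triflate.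

Step 12
Reactants: 14 silyl ether of the syn β-hydroxy Weinreb amide; 21 3,5-bis(benzyloxy)-2-(trimethylsilyl)phenyl trifluoromethanesulfonate
Product: 25 (2R,3R)-5,7-bis(benzyloxy)-2-[3,4-bis(benzyloxy)phenyl]-3-[2,4-bis(benzyloxy)-6-fluorophenyl]chroman-4-one (2,3-cis), via potassium alkoxide 22 (not isolated), via aryne 23 (not isolated), via hemiaminal alkoxide 24 (not isolated)
Conditions: 21 (2.5 equiv), KF, 18-crown-6, THF, 0 °C → rt; cold aq NH4Cl; crude product taken directly into step 13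
Reagents that add atoms: none
Why: Proposed new method: fluoride removes the trimethylsilyl group from 14 and from 21, giving alkoxide 22 and, after loss of triflate, aryne 23; the alkoxide adds to the aryne carbon remote from the flanking benzyloxy group, which places the aryl anion next to that inductively stabilising oxygen, and the anion then attacks the amide carbonyl to give hemiaminal alkoxide 24, which collapses to ketone 25 only on the buffered quench. The closest known reactions are the fluoride-mediated annulation of arynes with methyl salicylates to xanthones (aryloxide addition, then acyl capture of the aryl anion) and the O–H insertion of aliphatic alcohols into arynes. Ring C closes by 6-exo-trig acyl substitution, forming C8a–O1 and C4a–C4. No stereocentre is made: C2 and C3 come from the syn aldol and are not touched (C2 reacts through oxygen), so the syn pair becomes the 2,3-cis pair. The step needs regioselective aryne capture, secured by the 3-benzyloxy substituent of 23, and acylation of the aryl anion faster than its protonation, secured by having no O–H in the flask (silyl ether in place of the alcohol, THF in place of acetonitrile). It also needs C3 to survive, which is why the acceptor is the N-methoxy-N-methylamide and not an ester: no alkoxide is expelled and C4 stays tetrahedral until work-up, whereas a methyl ester would release methoxide next to an epimerisable 3-aryl ketone.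

Step 13
Reactants: 25 cis-chromanone
Product: 26 (2R,3S,4R)-5,7-bis(benzyloxy)-2-[3,4-bis(benzyloxy)phenyl]-3-[2,4-bis(benzyloxy)-6-fluorophenyl]chroman-4-ol (all-cis)
Conditions: NaBH4, CeCl3·7H2O, THF/MeOH, −20 °C
Reagents that add atoms: none
Why: Borohydride reduction under Luche conditions removes the epimerisable ketone at once; hydride should add anti to the pseudo-axial C3 aryl group to give mainly the all-cis 4-ol, a centre that is erased again in step 21.

Step 14
Reactants: 26 all-cis chroman-4-ol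
Product: 27 (2R,3R,4R)-5,7-bis(benzyloxy)-2-[3,4-bis(benzyloxy)phenyl]-3-[2,4-bis(benzyloxy)-6-fluorophenyl]-4-(tert-butyldimethylsilyloxy)chroman
Conditions: t-BuMe2SiOTf, 2,6-lutidine, CH2Cl2, −78 → 0 °C
Reagents that add atoms: tert-butyldimethylsilyl trifluoromethanesulfonate, CC(C)(C)[Si](C)(C)OS(=O)(=O)C(F)(F)F
Why: Silyl triflate silylation of the hindered benzylic alcohol protects it against the base of step 18 and keeps its oxygen from displacing the aryl fluorine later.

Step 15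
Reactants: 28 4-(benzyloxy)benzoyl chloride
Product: 29 3-[4-(benzyloxy)phenyl]-N-methoxy-N-methyl-3-oxopropanamide
Conditions: LiN(i-Pr)2, N-methoxy-N-methylacetamide, THF, −78 °C; then 28, −78 °C; aq NH4Cl
Reagents that add atoms: N-methoxy-N-methylacetamide, CC(=O)N(C)OC
Why: Crossed Claisen-type C-acylation of the amide lithium enolate (used in twofold amount, since the product is deprotonated) by the acid chloride gives the β-keto Weinreb amide.

Step 16
Reactants: 29 β-keto Weinreb amide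
Product: 30 (S)-3-[4-(benzyloxy)phenyl]-3-hydroxy-N-methoxy-N-methylpropanamide
Conditions: RuCl[(S,S)-TsDPEN](p-cymene) (cat.), HCO2H/Et3N (5:2), 40 °C
Reagents that add atoms: none
Why: Noyori asymmetric transfer hydrogenation: as with other aryl alkyl ketones the (S,S)-TsDPEN ruthenium hydride delivers hydrogen to the face that gives the (S)-benzylic alcohol, the aryl ring lying under the arene ligand.

Step 17
Reactants: 30 (S)-β-hydroxy Weinreb amide
Product: 31 (S)-3-[4-(benzyloxy)phenyl]-N-methoxy-N-methyl-3-(triethylsilyloxy)propanamide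
Conditions: Et3SiCl, imidazole, DMF, 0 °C → rt
Reagents that add atoms: chlorotriethylsilane, CC[Si](CC)(CC)Cl
Why: Silylation of the alcohol as the triethylsilyl ether, which is stable to the aryllithium but more labile to fluoride than the tert-butyldimethylsilyl ether of 27.

Step 18
Reactants: 27 upper-unit silyl ether; 31 (S)-β-silyloxy Weinreb amide
Product: 33 (S)-3-[4-(benzyloxy)phenyl]-1-{4,6-bis(benzyloxy)-3-[(2R,3R,4R)-5,7-bis(benzyloxy)-2-[3,4-bis(benzyloxy)phenyl]-4-(tert-butyldimethylsilyloxy)chroman-3-yl]-2-fluorophenyl}-3-(triethylsilyloxy)propan-1-one, via aryllithium 32 (not isolated)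
Conditions: LiTMP (from 2,2,6,6-tetramethylpiperidine and n-BuLi), THF, −78 °C; then 31, −78 → −50 °C; aq NH4Cl
Reagents that add atoms: none
Why: Directed ortho-metalation followed by Weinreb ketone synthesis: the amide base removes the most acidic ring proton, the one flanked by fluorine and benzyloxy, and aryllithium 32 is acylated by the Weinreb amide without over-addition.

Step 19
Reactants: 33 β-silyloxy aryl ketone
Product: 35 (2S)-5,7-bis(benzyloxy)-2-[4-(benzyloxy)phenyl]-8-[(2R,3R,4R)-5,7-bis(benzyloxy)-2-[3,4-bis(benzyloxy)phenyl]-4-(tert-butyldimethylsilyloxy)chroman-3-yl]chroman-4-one, via ammonium alkoxide 34 (not isolated)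
Conditions: Bu4NF (0.5 equiv), THF, −20 → 0 °C
Reagents that add atoms: none
Why: Fluoride-triggered desilylation gives alkoxide 34, which displaces the fluorine ortho to the ketone (intramolecular SNAr, six-membered ring) and so regenerates fluoride; the carbinol C–O bond is not touched, so C2'' keeps its (S) configuration.

Step 20
Reactants: 35 lower flavanone silyl ether
Product: 36 (2S)-5,7-bis(benzyloxy)-2-[4-(benzyloxy)phenyl]-8-[(2R,3S,4R)-5,7-bis(benzyloxy)-2-[3,4-bis(benzyloxy)phenyl]-4-hydroxychroman-3-yl]chroman-4-one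
Conditions: Bu4NF, AcOH (1:1), THF, rt
Reagents that add atoms: none
Why: Fluoride desilylation buffered with acetic acid frees the C4 hydroxyl without opening the base-sensitive flavanone ring (retro-oxa-Michael) or ionising the electron-rich benzylic position.

Step 21
Reactants: 36 flavan-4-ol
Product: 37 (2R,3R)-5,7-bis(benzyloxy)-2-[3,4-bis(benzyloxy)phenyl]-3-{(2S)-5,7-bis(benzyloxy)-2-[4-(benzyloxy)phenyl]-4-oxochroman-8-yl}chroman-4-one
Conditions: Dess–Martin periodinane, CH2Cl2, 0 °C → rt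
Reagents that add atoms: none
Why: Dess–Martin oxidation under near-neutral conditions restores the C4 ketone, and no base is present that could epimerise the 2,3-cis C3–H.

Step 22
Reactants: 37 hepta-O-benzyl biflavanone
Product: 38 (2R,3R)-2-(3,4-dihydroxyphenyl)-5,7-dihydroxy-3-[(2S)-5,7-dihydroxy-2-(4-hydroxyphenyl)-4-oxochroman-8-yl]chroman-4-one (CNP0105436.1)
Conditions: H2 (1 atm), 10% Pd/C, EtOAc/MeOH, rt
Reagents that add atoms: none
Why: Hydrogenolysis over Pd/C cleaves all seven benzyl ethers under neutral conditions, which leaves the cis C3 centre and both flavanone rings intact.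

**Compound list**

1 | 5-fluororesorcinol | Oc1cc(O)cc(F)c1 | starting material
2 | 1,3-bis(benzyloxy)-5-fluorobenzene | Fc1cc(OCc2ccccc2)cc(OCc2ccccc2)c1 | intermediate
3 | 2,4-bis(benzyloxy)-6-fluorobenzaldehyde | O=Cc1c(F)cc(OCc2ccccc2)cc1OCc1ccccc1 | intermediate
4 | trans-5-[2,4-bis(benzyloxy)-6-fluorophenyl]-4-tosyl-4,5-dihydrooxazole (racemic) | Cc1ccc(cc1)S(=O)(=O)C1N=COC1c1c(F)cc(OCc2ccccc2)cc1OCc1ccccc1 | intermediate (not isolated)
5 | 2-[2,4-bis(benzyloxy)-6-fluorophenyl]acetonitrile | N#CCc1c(F)cc(OCc2ccccc2)cc1OCc1ccccc1 | intermediate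
6 | 2-[2,4-bis(benzyloxy)-6-fluorophenyl]acetic acid | OC(=O)Cc1c(F)cc(OCc2ccccc2)cc1OCc1ccccc1 | intermediate
7 | (R)-4-benzyloxazolidin-2-one | O=C1N[C@H](Cc2ccccc2)CO1 | starting material
8 | 2-[2,4-bis(benzyloxy)-6-fluorophenyl]acetic pivalic anhydride | CC(C)(C)C(=O)OC(=O)Cc1c(F)cc(OCc2ccccc2)cc1OCc1ccccc1 | intermediate (not isolated)
9 | (R)-4-benzyl-3-{2-[2,4-bis(benzyloxy)-6-fluorophenyl]acetyl}oxazolidin-2-one | O=C(Cc1c(F)cc(OCc2ccccc2)cc1OCc1ccccc1)N1[C@H](Cc2ccccc2)COC1=O | intermediate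
10 | 3,4-bis(benzyloxy)benzaldehyde | O=Cc1ccc(OCc2ccccc2)c(OCc2ccccc2)c1 | starting material
11 | Z(O)-dibutylboron enolate of 9 | CCCCB(CCCC)O/C(=C\c1c(F)cc(OCc2ccccc2)cc1OCc1ccccc1)N1[C@H](Cc2ccccc2)COC1=O | intermediate (not isolated)
12 | (R)-4-benzyl-3-{(2R,3R)-3-[3,4-bis(benzyloxy)phenyl]-2-[2,4-bis(benzyloxy)-6-fluorophenyl]-3-hydroxypropanoyl}oxazolidin-2-one | O=C([C@H](c1c(F)cc(OCc2ccccc2)cc1OCc1ccccc1)[C@@H](O)c1ccc(OCc2ccccc2)c(OCc2ccccc2)c1)N1[C@H](Cc2ccccc2)COC1=O | intermediate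
13 | (2R,3R)-3-[3,4-bis(benzyloxy)phenyl]-2-[2,4-bis(benzyloxy)-6-fluorophenyl]-3-hydroxy-N-methoxy-N-methylpropanamide | CON(C)C(=O)[C@H](c1c(F)cc(OCc2ccccc2)cc1OCc1ccccc1)[C@@H](O)c1ccc(OCc2ccccc2)c(OCc2ccccc2)c1 | intermediate
14 | (2R,3R)-3-[3,4-bis(benzyloxy)phenyl]-2-[2,4-bis(benzyloxy)-6-fluorophenyl]-N-methoxy-N-methyl-3-(trimethylsilyloxy)propanamide | CON(C)C(=O)[C@H](c1c(F)cc(OCc2ccccc2)cc1OCc1ccccc1)[C@@H](O[Si](C)(C)C)c1ccc(OCc2ccccc2)c(OCc2ccccc2)c1 | intermediate
15 | 3,5-bis(benzyloxy)phenol | Oc1cc(OCc2ccccc2)cc(OCc2ccccc2)c1 | starting material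
16 | 3,5-bis(benzyloxy)phenyl N-isopropylcarbamate | CC(C)NC(=O)Oc1cc(OCc2ccccc2)cc(OCc2ccccc2)c1 | intermediate
17 | 3,5-bis(benzyloxy)phenyl N-(tert-butyldimethylsilyl)-N-isopropylcarbamate | CC(C)N(C(=O)Oc1cc(OCc2ccccc2)cc(OCc2ccccc2)c1)[Si](C)(C)C(C)(C)C | intermediate (not isolated)
18 | 2-lithio derivative of 17 | [Li]c1c(OC(=O)N(C(C)C)[Si](C)(C)C(C)(C)C)cc(OCc2ccccc2)cc1OCc1ccccc1 | intermediate (not isolated)
19 | 3,5-bis(benzyloxy)-2-(trimethylsilyl)phenyl N-isopropylcarbamate | CC(C)NC(=O)Oc1cc(OCc2ccccc2)cc(OCc2ccccc2)c1[Si](C)(C)C | intermediate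
20 | 3,5-bis(benzyloxy)-2-(trimethylsilyl)phenol | C[Si](C)(C)c1c(O)cc(OCc2ccccc2)cc1OCc1ccccc1 | intermediate (not isolated)
21 | 3,5-bis(benzyloxy)-2-(trimethylsilyl)phenyl trifluoromethanesulfonate | C[Si](C)(C)c1c(OCc2ccccc2)cc(OCc2ccccc2)cc1OS(=O)(=O)C(F)(F)F | intermediate
22 | potassium alkoxide of 13 | CON(C)C(=O)[C@H](c1c(F)cc(OCc2ccccc2)cc1OCc1ccccc1)[C@@H]([O-])c1ccc(OCc2ccccc2)c(OCc2ccccc2)c1.[K+] | intermediate (not isolated)
23 | 3,5-bis(benzyloxy)benzyne | C1#CC(OCc2ccccc2)=CC(OCc2ccccc2)=C1 | intermediate (not isolated)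
24 | potassium (2R,3R)-5,7-bis(benzyloxy)-2-[3,4-bis(benzyloxy)phenyl]-3-[2,4-bis(benzyloxy)-6-fluorophenyl]-4-[methoxy(methyl)amino]chroman-4-olate | Fc1cc(OCc2ccccc2)cc(OCc2ccccc2)c1[C@H]1C([O-])(N(C)OC)c2c(OCc3ccccc3)cc(OCc3ccccc3)cc2O[C@H]1c1ccc(OCc2ccccc2)c(OCc2ccccc2)c1.[K+] | intermediate (not isolated)
25 | (2R,3R)-5,7-bis(benzyloxy)-2-[3,4-bis(benzyloxy)phenyl]-3-[2,4-bis(benzyloxy)-6-fluorophenyl]chroman-4-one (2,3-cis) | Fc1cc(OCc2ccccc2)cc(OCc2ccccc2)c1[C@H]1C(=O)c2c(OCc3ccccc3)cc(OCc3ccccc3)cc2O[C@H]1c1ccc(OCc2ccccc2)c(OCc2ccccc2)c1 | intermediate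
26 | (2R,3S,4R)-5,7-bis(benzyloxy)-2-[3,4-bis(benzyloxy)phenyl]-3-[2,4-bis(benzyloxy)-6-fluorophenyl]chroman-4-ol (all-cis) | Fc1cc(OCc2ccccc2)cc(OCc2ccccc2)c1[C@H]1[C@@H](O)c2c(OCc3ccccc3)cc(OCc3ccccc3)cc2O[C@H]1c1ccc(OCc2ccccc2)c(OCc2ccccc2)c1 | intermediate
27 | (2R,3R,4R)-5,7-bis(benzyloxy)-2-[3,4-bis(benzyloxy)phenyl]-3-[2,4-bis(benzyloxy)-6-fluorophenyl]-4-(tert-butyldimethylsilyloxy)chroman | Fc1cc(OCc2ccccc2)cc(OCc2ccccc2)c1[C@H]1[C@@H](O[Si](C)(C)C(C)(C)C)c2c(OCc3ccccc3)cc(OCc3ccccc3)cc2O[C@H]1c1ccc(OCc2ccccc2)c(OCc2ccccc2)c1 | intermediate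
28 | 4-(benzyloxy)benzoyl chloride | O=C(Cl)c1ccc(OCc2ccccc2)cc1 | starting material
29 | 3-[4-(benzyloxy)phenyl]-N-methoxy-N-methyl-3-oxopropanamide | CON(C)C(=O)CC(=O)c1ccc(OCc2ccccc2)cc1 | intermediate
30 | (S)-3-[4-(benzyloxy)phenyl]-3-hydroxy-N-methoxy-N-methylpropanamide | CON(C)C(=O)C[C@H](O)c1ccc(OCc2ccccc2)cc1 | intermediate
31 | (S)-3-[4-(benzyloxy)phenyl]-N-methoxy-N-methyl-3-(triethylsilyloxy)propanamide | CON(C)C(=O)C[C@H](O[Si](CC)(CC)CC)c1ccc(OCc2ccccc2)cc1 | intermediate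
32 | aryllithium from 27, lithium on the fluoroarene carbon between F and OBn | [Li]c1c(F)c([C@H]2[C@@H](O[Si](C)(C)C(C)(C)C)c3c(OCc4ccccc4)cc(OCc4ccccc4)cc3O[C@H]2c2ccc(OCc3ccccc3)c(OCc3ccccc3)c2)c(OCc2ccccc2)cc1OCc1ccccc1 | intermediate (not isolated)
33 | (S)-3-[4-(benzyloxy)phenyl]-1-{4,6-bis(benzyloxy)-3-[(2R,3R,4R)-5,7-bis(benzyloxy)-2-[3,4-bis(benzyloxy)phenyl]-4-(tert-butyldimethylsilyloxy)chroman-3-yl]-2-fluorophenyl}-3-(triethylsilyloxy)propan-1-one | O=C(C[C@H](O[Si](CC)(CC)CC)c1ccc(OCc2ccccc2)cc1)c1c(F)c([C@H]2[C@@H](O[Si](C)(C)C(C)(C)C)c3c(OCc4ccccc4)cc(OCc4ccccc4)cc3O[C@H]2c2ccc(OCc3ccccc3)c(OCc3ccccc3)c2)c(OCc2ccccc2)cc1OCc1ccccc1 | intermediate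
34 | tetrabutylammonium alkoxide from 33 (triethylsilyl group removed) | O=C(C[C@H]([O-])c1ccc(OCc2ccccc2)cc1)c1c(F)c([C@H]2[C@@H](O[Si](C)(C)C(C)(C)C)c3c(OCc4ccccc4)cc(OCc4ccccc4)cc3O[C@H]2c2ccc(OCc3ccccc3)c(OCc3ccccc3)c2)c(OCc2ccccc2)cc1OCc1ccccc1.CCCC[N+](CCCC)(CCCC)CCCC | intermediate (not isolated)
35 | (2S)-5,7-bis(benzyloxy)-2-[4-(benzyloxy)phenyl]-8-[(2R,3R,4R)-5,7-bis(benzyloxy)-2-[3,4-bis(benzyloxy)phenyl]-4-(tert-butyldimethylsilyloxy)chroman-3-yl]chroman-4-one | O=C1C[C@@H](c2ccc(OCc3ccccc3)cc2)Oc2c1c(OCc1ccccc1)cc(OCc1ccccc1)c2[C@H]1[C@@H](O[Si](C)(C)C(C)(C)C)c2c(OCc3ccccc3)cc(OCc3ccccc3)cc2O[C@H]1c1ccc(OCc2ccccc2)c(OCc2ccccc2)c1 | intermediate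
36 | (2S)-5,7-bis(benzyloxy)-2-[4-(benzyloxy)phenyl]-8-[(2R,3S,4R)-5,7-bis(benzyloxy)-2-[3,4-bis(benzyloxy)phenyl]-4-hydroxychroman-3-yl]chroman-4-one | O=C1C[C@@H](c2ccc(OCc3ccccc3)cc2)Oc2c1c(OCc1ccccc1)cc(OCc1ccccc1)c2[C@H]1[C@@H](O)c2c(OCc3ccccc3)cc(OCc3ccccc3)cc2O[C@H]1c1ccc(OCc2ccccc2)c(OCc2ccccc2)c1 | intermediate
37 | (2R,3R)-5,7-bis(benzyloxy)-2-[3,4-bis(benzyloxy)phenyl]-3-{(2S)-5,7-bis(benzyloxy)-2-[4-(benzyloxy)phenyl]-4-oxochroman-8-yl}chroman-4-one | O=C1C[C@@H](c2ccc(OCc3ccccc3)cc2)Oc2c1c(OCc1ccccc1)cc(OCc1ccccc1)c2[C@H]1C(=O)c2c(OCc3ccccc3)cc(OCc3ccccc3)cc2O[C@H]1c1ccc(OCc2ccccc2)c(OCc2ccccc2)c1 | intermediate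
38 | (2R,3R)-2-(3,4-dihydroxyphenyl)-5,7-dihydroxy-3-[(2S)-5,7-dihydroxy-2-(4-hydroxyphenyl)-4-oxochroman-8-yl]chroman-4-one | O=C1C[C@@H](c2ccc(O)cc2)Oc2c1c(O)cc(O)c2[C@H]1C(=O)c2c(O)cc(O)cc2O[C@H]1c1ccc(O)c(O)c1 | target

**Step count and risks**

Total steps: 22. Longest linear sequence: 16 (steps 1–8, 12–14, 18–22). Steps 9–11 (aryne precursor) and 15–17 (lower-unit fragment) are side branches.

Steps most likely to fail:

1. Step 12 (aryne annulation). The aryl anion may be protonated or may abstract the C3 proton before it reaches the amide carbonyl. The free alkoxide may also fragment by retro-aldol cleavage before it meets the aryne. Either process diverts material from ring closure or erodes the cis relationship. Fallback (known reaction types only: Weinreb ketone synthesis and intramolecular SNAr), setting out from 13 and 2 and returning at 25: 13 is silylated with Et3SiCl and imidazole to the triethylsilyl ether of the hydroxy amide F1. Compound 2 is lithiated between fluorine and benzyloxy with LiTMP in THF at −78 °C to 2,4-bis(benzyloxy)-6-fluorophenyllithium F2, which adds to F1 to give the diaryl ketone F3. A substoichiometric charge of Bu4NF at low temperature then removes the silyl group, and the alkoxide displaces the fluorine ortho to the carbonyl. This closes ring C through the same C8a–O1 bond and gives 25, which is reduced immediately as in step 13. Only the fluorine on the ketone-bearing ring is activated, so the fluorine of the α-aryl group stays in place for step 19.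

2. Step 19 (desilylative SNAr). Retro-aldol cleavage or β-elimination of the released alkoxide may outrun fluoride displacement, which would scramble C2'' or leave an open-chain enone. Fallback, setting out from 27 and returning at 35: aryllithium 32 (made as in step 18) is quenched with N-methoxy-N-methylacetamide to give the methyl ketone F4. 2-(Methylsulfonyl)ethanol and NaH in DMF exchange the activated fluorine for hydroxyl, giving the 2'-hydroxyacetophenone F5. Claisen–Schmidt condensation with 4-(benzyloxy)benzaldehyde (KOH, EtOH) gives the 2'-hydroxychalcone F6. Oxa-Michael cyclisation (NaOAc, EtOH, reflux) should then give 35 together with its C2'' epimer F7; the two are diastereomers and are separated by chromatography.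

3. Step 18 (lithiation and acylation). Acyl transfer from the Weinreb amide to the doubly ortho-substituted aryllithium may be slow, so that enolisation of the amide, loss of lithium fluoride from 32 or benzylic deprotonation overtakes ketone formation. Fallback, setting out from 31 and 27 and returning at 33: 31 is reduced with i-Bu2AlH in CH2Cl2 at −78 °C to (S)-3-[4-(benzyloxy)phenyl]-3-(triethylsilyloxy)propanal F8. Aryllithium 32 adds to this aldehyde at −78 °C, where carbonyl addition is fast, giving the secondary benzylic alcohol F9 as a mixture of carbinol epimers. Dess–Martin oxidation converts both epimers into ketone 33.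

**Further compounds**

F1 | step 12 | (2R,3R)-3-[3,4-bis(benzyloxy)phenyl]-2-[2,4-bis(benzyloxy)-6-fluorophenyl]-N-methoxy-N-methyl-3-(triethylsilyloxy)propanamide | CON(C)C(=O)[C@H](c1c(F)cc(OCc2ccccc2)cc1OCc1ccccc1)[C@@H](O[Si](CC)(CC)CC)c1ccc(OCc2ccccc2)c(OCc2ccccc2)c1
F2 | step 12 | 2,4-bis(benzyloxy)-6-fluorophenyllithium | [Li]c1c(F)cc(OCc2ccccc2)cc1OCc1ccccc1
F3 | step 12 | (2R,3R)-3-[3,4-bis(benzyloxy)phenyl]-1,2-bis[2,4-bis(benzyloxy)-6-fluorophenyl]-3-(triethylsilyloxy)propan-1-one | O=C(c1c(F)cc(OCc2ccccc2)cc1OCc1ccccc1)[C@H](c1c(F)cc(OCc2ccccc2)cc1OCc1ccccc1)[C@@H](O[Si](CC)(CC)CC)c1ccc(OCc2ccccc2)c(OCc2ccccc2)c1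
F4 | step 19 | 1-{4,6-bis(benzyloxy)-3-[(2R,3R,4R)-5,7-bis(benzyloxy)-2-[3,4-bis(benzyloxy)phenyl]-4-(tert-butyldimethylsilyloxy)chroman-3-yl]-2-fluorophenyl}ethan-1-one | CC(=O)c1c(F)c([C@H]2[C@@H](O[Si](C)(C)C(C)(C)C)c3c(OCc4ccccc4)cc(OCc4ccccc4)cc3O[C@H]2c2ccc(OCc3ccccc3)c(OCc3ccccc3)c2)c(OCc2ccccc2)cc1OCc1ccccc1
F5 | step 19 | 1-{4,6-bis(benzyloxy)-3-[(2R,3R,4R)-5,7-bis(benzyloxy)-2-[3,4-bis(benzyloxy)phenyl]-4-(tert-butyldimethylsilyloxy)chroman-3-yl]-2-hydroxyphenyl}ethan-1-one | CC(=O)c1c(O)c([C@H]2[C@@H](O[Si](C)(C)C(C)(C)C)c3c(OCc4ccccc4)cc(OCc4ccccc4)cc3O[C@H]2c2ccc(OCc3ccccc3)c(OCc3ccccc3)c2)c(OCc2ccccc2)cc1OCc1ccccc1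
F6 | step 19 | (E)-3-[4-(benzyloxy)phenyl]-1-{4,6-bis(benzyloxy)-3-[(2R,3R,4R)-5,7-bis(benzyloxy)-2-[3,4-bis(benzyloxy)phenyl]-4-(tert-butyldimethylsilyloxy)chroman-3-yl]-2-hydroxyphenyl}prop-2-en-1-one | O=C(/C=C/c1ccc(OCc2ccccc2)cc1)c1c(O)c([C@H]2[C@@H](O[Si](C)(C)C(C)(C)C)c3c(OCc4ccccc4)cc(OCc4ccccc4)cc3O[C@H]2c2ccc(OCc3ccccc3)c(OCc3ccccc3)c2)c(OCc2ccccc2)cc1OCc1ccccc1
F7 | step 19 | (2R)-5,7-bis(benzyloxy)-2-[4-(benzyloxy)phenyl]-8-[(2R,3R,4R)-5,7-bis(benzyloxy)-2-[3,4-bis(benzyloxy)phenyl]-4-(tert-butyldimethylsilyloxy)chroman-3-yl]chroman-4-one (C2'' epimer of 35) | O=C1C[C@H](c2ccc(OCc3ccccc3)cc2)Oc2c1c(OCc1ccccc1)cc(OCc1ccccc1)c2[C@H]1[C@@H](O[Si](C)(C)C(C)(C)C)c2c(OCc3ccccc3)cc(OCc3ccccc3)cc2O[C@H]1c1ccc(OCc2ccccc2)c(OCc2ccccc2)c1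
F8 | step 18 | (S)-3-[4-(benzyloxy)phenyl]-3-(triethylsilyloxy)propanal | O=CC[C@H](O[Si](CC)(CC)CC)c1ccc(OCc2ccccc2)cc1
F9 | step 18 | (3S)-3-[4-(benzyloxy)phenyl]-1-{4,6-bis(benzyloxy)-3-[(2R,3R,4R)-5,7-bis(benzyloxy)-2-[3,4-bis(benzyloxy)phenyl]-4-(tert-butyldimethylsilyloxy)chroman-3-yl]-2-fluorophenyl}-3-(triethylsilyloxy)propan-1-ol (C1 epimer mixture) | OC(C[C@H](O[Si](CC)(CC)CC)c1ccc(OCc2ccccc2)cc1)c1c(F)c([C@H]2[C@@H](O[Si](C)(C)C(C)(C)C)c3c(OCc4ccccc4)cc(OCc4ccccc4)cc3O[C@H]2c2ccc(OCc3ccccc3)c(OCc3ccccc3)c2)c(OCc2ccccc2)cc1OCc1ccccc1
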